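## Analysis of the target

The target is one benzene ring with three substituents in a 1,2,4-relationship: C1 carries the side chain, C2 a methoxy group and C4 a methyl group, while C3, C5 and C6 are unsubstituted. The side chain is a three-carbon unit joined to the ring through its central carbon, a tertiary benzylic carbinol carbon that bears a free hydroxyl and two CH2O-C(=O)CH(CH3)2 arms. Because the two arms are identical, this carbon is not a stereocentre and the molecule is achiral; no stereocontrol is needed, and chiral intermediates may be racemic. The sensitive groups are the tertiary benzylic alcohol, which ionises easily in acid because an ortho-methoxy and a para-methyl group stabilise the cation, and the two esters, which lie 1,2 to that hydroxyl and can migrate or be cleaved under base. The difficulty is twofold: the side chain sits ortho to methoxy and para to methyl, the minor site of electrophilic attack on the simple methoxytoluene, and the benzylic carbon is fully substituted and fully oxygenated. The strategy rests on the ring atoms C2(OMe)-C3(H)-C4(Me)-C5(H), which are the carbon skeleton of a 1-methoxy-3-methyl-1,3-diene with the donor at one terminus. The remaining ring atoms C1 and C6 correspond to a terminal acyl alkyne whose acyl carbon is the future carbinol carbon. The ring can therefore be assembled from non-aromatic matter with the 1,2,4-pattern fixed by connectivity rather than by directing effects.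

## Retrosynthetic reasoning

**14 to 13.** The bond between one methylene carbon and its ester oxygen is cut and that methylene is reconnected to the tertiary oxygen, giving the 2-aryl epoxide 13. Since the two arms of 14 are identical, either can be attached last. The opening that adds the second isobutyryloxy group also releases the tertiary hydroxyl, so no protecting group is needed. The forward reaction must deliver a carboxylate to the unsubstituted epoxide carbon without ionising the benzylic C-O bond.

**13 to 12.** The C-C bond between the carbinol carbon and the epoxide methylene is cut, which is a one-carbon methylene transfer in the forward sense. This returns the carbinol carbon to a ketone carbonyl, the oxidation level an acyl alkyne brings with it, and leaves one acyloxymethyl arm already finished in 12. The forward step must add a methylene to a hindered, enolisable aryl ketone without disturbing the neighbouring ester.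

**12 to 3 and 10, through 11.** Two ring bonds are cut: C1-C2, between the acyl-bearing and the methoxy-bearing carbon, and C5-C6, between the two adjacent unsubstituted carbons. A saturated two-carbon bridge is restored between C2 and C5, which leads back to the bicyclic adduct 11 and from there to diene 3 and ynone 10. These bonds are chosen because the polarisation of both partners then places the acyl carbon next to the methoxy carbon, the relationship that substitution on the arene gives poorly. The forward reaction must give the cycloaddition in this orientation and then lose the bridge thermally to reveal the arene.

**3 to 1, through 2.** Diene 3 is the dienol methyl ether of enone 1. The disconnection is the enol ether C-O bond together with a shift of the ring double bond, passing through ketal 2. The forward reaction must end at the linearly conjugated isomer, with the methoxy group on a diene terminus.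

**10 to 9, then 7 and 8.** The bond between the acyl carbon and the alkyne carbon is cut. A silyl group on the alkyne (in 9, from 8) lets the acid chloride 7 be attached by Lewis-acid-promoted substitution at the silicon-bearing carbon, and it is removed afterwards to uncover the terminal ynone 10.

**7 to 6, then 4 and 5.** The acid chloride 7 comes from acid 6, which is disconnected at the ester C-O bond into the hydroxy acid 4 and the acyl chloride 5. Both isobutyrate groups of the target thus derive from simple isobutyryl sources.

## Alternatives that were turned down

Alternative 1: The arene is again made from an alkyne and a six-membered diene, but with the roles reversed. The ring bonds C1-C6 and C2-C3 would form by inverse-demand cycloaddition of 4-methyl-2H-pyran-2-one A2 with the ynol ether 5-(methoxyethynyl)-2,2-dimethyl-5-(trimethylsilyloxy)-1,3-dioxane A3. Decarboxylative cycloreversion would then give 5-(2-methoxy-4-methylphenyl)-2,2-dimethyl-5-(trimethylsilyloxy)-1,3-dioxane A1.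
- In its favour: A3 already holds the complete three-carbon carbinol unit with all three oxygens, so no ylide or epoxide chemistry on an alpha-acyloxy ketone is needed. On this point it is stronger than the chosen route.
- Against it: A2 carries no acceptor group and is a weak electrophilic diene, and A3 is a disubstituted alkyne with a quaternary propargylic centre. The cycloaddition would therefore need forcing temperatures, at which ynol ethers are not durable.
- Against it: regiochemistry depends only on the nucleophilic carbon of A3 attacking C6 of A2, with no second substituent reinforcing it.
- Against it: the end game must strip an acetonide and a silyl ether with acid from a tertiary benzylic carbinol that ionises readily, and then acylate twice.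
- Comparison: the step count is similar. The chosen route offers electronically matched partners, two substituents that direct in the same sense, a well-precedented cycloaddition type for exactly this ortho-methoxy aryl ketone pattern, and no protecting groups.

Alternative 2: Both C-C bonds from the carbinol carbon to its methylenes are cut at once. A vinylcerium-type organometallic would add twice to methyl 2-methoxy-4-methylbenzoate A5 to give 3-(2-methoxy-4-methylphenyl)penta-1,4-dien-3-ol A4. Double oxidative cleavage with reductive work-up would give 2-(2-methoxy-4-methylphenyl)propane-1,2,3-triol A6, whose two primary hydroxyls would be acylated.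
- In its favour: the arene is bought with the correct pattern, the sequence is two-directional and only about four steps long. On step economy and on the reliability of its first step it is stronger than the chosen route.
- Against it: A4 is a doubly allylic, benzylic tertiary alcohol on an electron-rich ring and should ionise or transpose with traces of acid.
- Against it: the cleavage passes through a 2-aryl-2-hydroxy-1,3-dialdehyde stage that can lose a formyl group by retro-aldol or retro-Claisen fragmentation unless reduced at once, and the electron-rich ring competes for the oxidant.
- Against it: two carbons are discarded, and the regiochemical problem of the ring is bought away rather than solved.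
- Comparison: the chosen route is longer. In exchange it builds the 1,2,4-pattern from non-aromatic precursors with full regiocontrol, keeps the carbinol carbon as a stable ketone until late, uses no oxidant in the presence of the electron-rich arene, and installs the two arms separately, which would also allow unsymmetrical analogues.

Alternative 3: The aryl-to-central-carbon bond and both methylene-oxygen bonds would form in one operation. A trivalent iodine dicarboxylate with isobutyrate ligands, activated by a boron Lewis acid, would attack the alkene of 2-methoxy-4-methyl-1-(prop-2-en-1-yl)benzene A8. A phenonium shift of the aryl group and capture by two isobutyrates would give 2-(2-methoxy-4-methylphenyl)propane-1,3-diyl bis(2-methylpropanoate) A7.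
- In its favour: both ester arms arrive in a single step from a simple allylarene, and the ortho-methoxy aryl group migrates well. To the carbon skeleton it is shorter than the chosen route.
- Against it: A7 lacks the tertiary hydroxyl. The missing oxidation would have to be a benzylic C-H hydroxylation at the most hindered carbon, in competition with the aryl methyl group and the activated ring, and no selective handle exists for it.
- Against it: the electron-rich ring can itself be oxidised by the iodane.
- Against it: A8 needs a regiodefined ortho-allylation, so the ring regiochemistry problem returns.
- Comparison: the chosen route carries the carbinol oxygen from the start as the ketone oxygen of the dienophile, so no late C-H oxidation is needed.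

Key step: step 6

Remark on the chemistry: the target has no stereocentre, so the chiral intermediates 11 and 13 are taken as racemates. Diene 3 is assumed to be usable as the acid-equilibrated mixture in which it should be the main isomer.

## Route

Step 1
Reactants: 1 3-methylcyclohex-2-en-1-one
Product: 3 1-methoxy-3-methylcyclohexa-1,3-diene, via 3,3-dimethoxy-1-methylcyclohex-1-ene 2 (not isolated)
Conditions: HC(OMe)3 (1.5 equiv), p-TsOH·H2O (cat.), MeOH, 0 °C to rt; then pyridinium p-toluenesulfonate (cat.), PhMe, 110 °C with removal of MeOH; distillation from K2CO3
Reagents that add atoms: trimethyl orthoformate, COC(OC)OC
Why: Acid-catalysed ketalisation with the orthoester followed by acid-catalysed loss of methanol is the standard dienol ether synthesis from enones. Reversible protonation through the common oxocarbenium ion should settle the mixture on the linearly conjugated isomer with the methoxy group on a diene terminus, as in steroidal 3-alkoxy-3,5-dienes; no stereocentre is formed.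

Step 2
Reactants: 4 glycolic acid; 5 isobutyryl chloride
Product: 6 2-[(2-methylpropanoyl)oxy]acetic acid
Conditions: 5 (1.1 equiv), neat, rt to 50 °C (HCl evolved); brief aqueous work-up
Reagents that add atoms: none
Why: O-Acylation of the primary hydroxyl of a hydroxy acid by an acid chloride, the way acetoxyacetic acid is made; the carboxyl group stays free for the next step.

Step 3
Reactants: 6 2-[(2-methylpropanoyl)oxy]acetic acid
Product: 7 2-chloro-2-oxoethyl 2-methylpropanoate
Conditions: (COCl)2 (1.2 equiv), DMF (cat.), CH2Cl2, 0 °C to rt
Reagents that add atoms: oxalyl chloride, ClC(=O)C(=O)Cl
Why: Acid chloride formation through the catalytic chloroiminium species; the by-products are gases and the ester is inert under these conditions.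

Step 4
Reactants: 7 2-chloro-2-oxoethyl 2-methylpropanoate; 8 bis(trimethylsilyl)acetylene
Product: 9 2-oxo-4-(trimethylsilyl)but-3-yn-1-yl 2-methylpropanoate
Conditions: AlCl3 (1.1 equiv), CH2Cl2, 0 °C; cold 1 M HCl quench
Reagents that add atoms: none
Why: Friedel-Crafts-type ipso-acylation of a silylalkyne, in which the acylium ion attacks the silicon-bearing carbon via a beta-silyl-stabilised vinyl cation and chlorotrimethylsilane is lost. The reaction stops after one acylation because the ynone product is deactivated.

Step 5
Reactants: 9 2-oxo-4-(trimethylsilyl)but-3-yn-1-yl 2-methylpropanoate
Product: 10 2-oxobut-3-yn-1-yl 2-methylpropanoate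
Conditions: Na2B4O7 (cat., 0.01 M aq.), MeOH, 20 °C, 5-10 min; pH 5 buffer quench; used at once
Reagents that add atoms: none
Why: Protodesilylation of a silyl ynone; the acyl group makes the alkynyl carbon a good leaving group from silicon, so a weakly basic borate buffer suffices. The short contact time should spare the ester and limit conjugate addition of the solvent.

Step 6
Reactants: 3 1-methoxy-3-methylcyclohexa-1,3-diene; 10 2-oxobut-3-yn-1-yl 2-methylpropanoate
Product: 12 2-(2-methoxy-4-methylphenyl)-2-oxoethyl 2-methylpropanoate, via bicyclo[2.2.2]octa-2,5-diene cycloadduct 11 (not isolated)
Conditions: 3 (1.5 equiv), BHT (cat.), o-xylene, 60 °C, then 145 °C (reflux, Ar stream to carry off ethylene); base-washed glassware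
Reagents that add atoms: none
Why: The electron-rich diene 3 and the electron-poor alkyne 10 should combine in a normal-demand, probably asynchronous Diels-Alder reaction to give the bicyclo[2.2.2]octa-2,5-diene 11. On further heating 11 should undergo a retro-Diels-Alder reaction that expels its saturated two-carbon bridge as ethylene; this is the only cycloreversion that yields an arene, and escape of the gas makes it irreversible. The closest known reaction type is the Alder-Rickert synthesis of ortho-methoxy aryl ketones and benzoates from 1-methoxycyclohexa-1,3-dienes and acetylenic carbonyl compounds. The one ring built, the benzene ring, closes by a concerted suprafacial [4+2] cycloaddition that forms the arene bonds C1-C2 and C5-C6, and it is unveiled by the [4+2] cycloreversion. No stereocentre remains, since the two bridgeheads of 11 form as a racemic pair and both become planar ring carbons. The step needs the ortho orientation, which is secured because the diene terminus remote from the methoxy group (vinylogous to it and next to the methyl-bearing carbon) has the largest HOMO coefficient and bonds to the unsubstituted beta-carbon of the ynone, leaving the methoxy-bearing terminus to bond to the acyl-bearing carbon; methoxy and methyl act in the same sense. It also needs the diene to react as the linear 1-methoxy isomer; the unconjugated isomer is no diene and the cross-conjugated 2-methoxy isomer should be the minor component, so 3 is used in excess and any regioisomeric ketone is removed by chromatography. The methoxy group is retained because it sits on a bridgehead of 11 from which no elimination path exists.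

Step 7
Reactants: 12 2-(2-methoxy-4-methylphenyl)-2-oxoethyl 2-methylpropanoate
Product: 13 rac-[2-(2-methoxy-4-methylphenyl)oxiran-2-yl]methyl 2-methylpropanoate
Conditions: Me3S+ I- (1.2 equiv), n-BuLi (1.1 equiv), THF, -10 °C; then 12, -10 °C to rt; chromatography on Et3N-deactivated silica
Reagents that add atoms: trimethylsulfonium iodide, C[S+](C)C.[I-]
Why: Corey-Chaykovsky epoxidation, in which the unstabilised sulfonium ylide adds to the ketone carbonyl and the betaine closes by intramolecular displacement of dimethyl sulfide. The low temperature and the high carbonyl reactivity of this ylide should favour addition over enolisation or attack on the ester. The new epoxide carbon forms as a racemate, and it stops being a stereocentre in step 8.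

Step 8
Reactants: 13 rac-[2-(2-methoxy-4-methylphenyl)oxiran-2-yl]methyl 2-methylpropanoate
Product: 14 2-hydroxy-2-(2-methoxy-4-methylphenyl)propane-1,3-diyl bis(2-methylpropanoate)
Conditions: i-PrCO2H (3 equiv), CsO2CCH(CH3)2 (0.3 equiv), DMF, 70 °C
Reagents that add atoms: isobutyric acid, CC(C)C(=O)O
Why: Nucleophilic ring opening of a 2,2-disubstituted epoxide by a carboxylate at the unsubstituted methylene, with the free acid protonating the tertiary alkoxide as it forms so that acyl migration is suppressed. Exchange with the ester already present is degenerate, and the product has two identical arms, so the carbinol carbon is achiral.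

## Compound list

1 | 3-methylcyclohex-2-en-1-one | CC1=CC(=O)CCC1 | starting material
2 | 3,3-dimethoxy-1-methylcyclohex-1-ene | COC1(OC)C=C(C)CCC1 | intermediate (not isolated)
3 | 1-methoxy-3-methylcyclohexa-1,3-diene | COC1=CC(C)=CCC1 | intermediate
4 | glycolic acid | OCC(=O)O | starting material
5 | isobutyryl chloride | CC(C)C(=O)Cl | starting material
6 | 2-[(2-methylpropanoyl)oxy]acetic acid | CC(C)C(=O)OCC(=O)O | intermediate
7 | 2-chloro-2-oxoethyl 2-methylpropanoate | CC(C)C(=O)OCC(=O)Cl | intermediate
8 | bis(trimethylsilyl)acetylene | C[Si](C)(C)C#C[Si](C)(C)C | starting material
9 | 2-oxo-4-(trimethylsilyl)but-3-yn-1-yl 2-methylpropanoate | CC(C)C(=O)OCC(=O)C#C[Si](C)(C)C | intermediate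
10 | 2-oxobut-3-yn-1-yl 2-methylpropanoate | C#CC(=O)COC(=O)C(C)C | intermediate
11 | rac-2-(1-methoxy-5-methylbicyclo[2.2.2]octa-2,5-dien-2-yl)-2-oxoethyl 2-methylpropanoate | COC12CCC(C=C1C(=O)COC(=O)C(C)C)C(C)=C2 | intermediate (not isolated)
12 | 2-(2-methoxy-4-methylphenyl)-2-oxoethyl 2-methylpropanoate | COc1cc(C)ccc1C(=O)COC(=O)C(C)C | intermediate
13 | rac-[2-(2-methoxy-4-methylphenyl)oxiran-2-yl]methyl 2-methylpropanoate | COc1cc(C)ccc1C1(COC(=O)C(C)C)CO1 | intermediate
14 | 2-hydroxy-2-(2-methoxy-4-methylphenyl)propane-1,3-diyl bis(2-methylpropanoate) | COc1cc(C)ccc1C(O)(COC(=O)C(C)C)COC(=O)C(C)C | target

## Step count and least certain steps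

Total: 8 steps. Longest linear sequence: 7 steps (steps 2 to 8, from 4 to 14). Step 1 is a one-step side branch that joins at step 6.

**Step 6 (key step).** The terminal ynone may be consumed by oligomerisation or conjugate addition before it meets the diene. The enol ether may be hydrolysed or isomerised by traces of acid at the temperature needed, and the cycloreversion may stall so that adduct and arene coexist. Any cross-conjugated diene isomer present would also erode regiochemical purity. The alpha-acyloxy methylene makes 10 more fragile than a simple ynone. The fallback keeps the same disconnection but takes the fragile arm out of the thermal step; it sets out from 3 and comes back at 12. Diene 3 would be heated with purchased but-3-yn-2-one under the same regime to give, through the cycloadduct rac-1-(1-methoxy-5-methylbicyclo[2.2.2]octa-2,5-dien-2-yl)ethan-1-one F1, the aryl ketone 1-(2-methoxy-4-methylphenyl)ethan-1-one F2. Side-chain bromination with CuBr2 in EtOAc/CHCl3 at reflux should give 2-bromo-1-(2-methoxy-4-methylphenyl)ethan-1-one F3, and displacement of bromide by CsO2CCH(CH3)2 in DMF at rt should give 12.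

**Step 1.** Equilibration may stop short, leaving the cross-conjugated and unconjugated enol ethers, or the product may hydrolyse back to the enone on handling. Either lowers the effective diene content and feeds the wrong regioisomer into step 6. The fallback does not start from 1 but from purchased 3-methylanisole F4, and comes back at 3. Birch reduction (Li, liquid NH3, THF, t-BuOH, -33 °C) should give 1-methoxy-5-methylcyclohexa-1,4-diene F5, and base-mediated conjugation (KOt-Bu, DMSO, rt) should move the enol ether double bond into conjugation to give 3.

**Step 5.** Conjugate addition of methanol or water to the freed ynone, methanolysis of the alpha-acyloxy ester and oligomerisation on concentration are all possible, because the product is a strong acceptor released in a protic, weakly basic medium. The fallback avoids the silyl stage; it sets out from 7 and comes back at 10. Coupling of 7 with purchased tributyl(ethynyl)stannane under PdCl2(PPh3)2 catalysis in 1,2-dichloroethane at rt to 50 °C should give 10 directly under neutral, aprotic conditions.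

**Step 7.** The basic ylide may enolise the alpha-acyloxy ketone or attack the ester, the ortho-substituted carbonyl may react slowly, and the electron-rich 2-aryl epoxide may rearrange on acidic silica. The fallback replaces steps 7 and 8 with non-basic chemistry; it sets out from 12 and comes back at 14. Methylenation with Zn, CH2Br2 and TiCl4 in THF/CH2Cl2 (Takai-Lombardo conditions, selective for ketones over esters) should give 2-(2-methoxy-4-methylphenyl)prop-2-en-1-yl 2-methylpropanoate F6. Dihydroxylation with OsO4 (cat.) and N-methylmorpholine N-oxide in acetone/water should give rac-2,3-dihydroxy-2-(2-methoxy-4-methylphenyl)propyl 2-methylpropanoate F7. Acylation of its primary hydroxyl with 5 and 2,4,6-collidine in CH2Cl2 at -20 °C should give 14, the tertiary hydroxyl being too hindered to react.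

**Step 8.** The benzylic C-O bond may ionise in the acidic medium and lead to hydride-shift rearrangement to an aldehyde, or acyl groups may be transferred intermolecularly from the product alkoxide. The aryl group carries two donors that stabilise the benzylic cation. The fallback removes the regiochemical question; it sets out from 13 and comes back at 14. Hydration of 13 with dilute HClO4 in THF/water at 0 °C gives the same diol whichever carbon water attacks, namely rac-2,3-dihydroxy-2-(2-methoxy-4-methylphenyl)propyl 2-methylpropanoate F7. This is then acylated at its primary hydroxyl with 5 and 2,4,6-collidine as above to give 14.

## Further compounds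

F1 | step 6 | rac-1-(1-methoxy-5-methylbicyclo[2.2.2]octa-2,5-dien-2-yl)ethan-1-one | COC12CCC(C=C1C(C)=O)C(C)=C2
F2 | step 6 | 1-(2-methoxy-4-methylphenyl)ethan-1-one | COc1cc(C)ccc1C(C)=O
F3 | step 6 | 2-bromo-1-(2-methoxy-4-methylphenyl)ethan-1-one | COc1cc(C)ccc1C(=O)CBr
F4 | step 1 | 3-methylanisole (1-methoxy-3-methylbenzene) | COc1cccc(C)c1
F5 | step 1 | 1-methoxy-5-methylcyclohexa-1,4-diene | COC1=CCC=C(C)C1
F0 | step 5 | none | none
F6 | step 7 | 2-(2-methoxy-4-methylphenyl)prop-2-en-1-yl 2-methylpropanoate | COc1cc(C)ccc1C(=C)COC(=O)C(C)C
F7 | step 7 | rac-2,3-dihydroxy-2-(2-methoxy-4-methylphenyl)propyl 2-methylpropanoate | COc1cc(C)ccc1C(O)(CO)COC(=O)C(C)C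
F0 | step 8 | none | none
A1 | alternative 1 | 5-(2-methoxy-4-methylphenyl)-2,2-dimethyl-5-(trimethylsilyloxy)-1,3-dioxane | COc1cc(C)ccc1C1(O[Si](C)(C)C)COC(C)(C)OC1
A2 | alternative 1 | 4-methyl-2H-pyran-2-one | CC1=CC(=O)OC=C1
A3 | alternative 1 | 5-(methoxyethynyl)-2,2-dimethyl-5-(trimethylsilyloxy)-1,3-dioxane | COC#CC1(O[Si](C)(C)C)COC(C)(C)OC1
A4 | alternative 2 | 3-(2-methoxy-4-methylphenyl)penta-1,4-dien-3-ol | COc1cc(C)ccc1C(O)(C=C)C=C
A5 | alternative 2 | methyl 2-methoxy-4-methylbenzoate | COC(=O)c1ccc(C)cc1OC
A6 | alternative 2 | 2-(2-methoxy-4-methylphenyl)propane-1,2,3-triol | COc1cc(C)ccc1C(O)(CO)CO
A7 | alternative 3 | 2-(2-methoxy-4-methylphenyl)propane-1,3-diyl bis(2-methylpropanoate) | COc1cc(C)ccc1C(COC(=O)C(C)C)COC(=O)C(C)C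
A8 | alternative 3 | 2-methoxy-4-methyl-1-(prop-2-en-1-yl)benzene | C=CCc1ccc(C)cc1OC
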